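**Retrosynthetic overview**
- The target comes from global O-demethylation of its hepta-O-methyl ether; all seven phenols are carried as methyl ethers from commercial building blocks.
- The dihydrofuran ring is the only ring made, in one [4+1] annulation that forms C2–C3 and then O1–C2 and sets both stereocentres.
- C2–C3 joins the methide carbon of an ortho-quinone methide (electrophile) to a veratryl carbon made nucleophilic as a chiral sulfonium ylide (an umpolung of the normally electrophilic benzylic C–O/C–Br carbon).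
- The ortho-quinone methide is generated in the same flask from an O-Boc salicylaldehyde and 3,5-dimethoxyphenyl Grignard reagent (addition, Boc shift, elimination).
- The (E)-stilbene arm is installed first by Heck coupling on the bromosalicylaldehyde; the ylide precursor is a one-step side branch.

Assumption: the benzylide of (1R,4R,5R)-isothiocineole reacts with the facial sense that gives (R,R)-stilbene oxide from benzaldehyde, which is 2S here because the CIP ranks of aryl and ring carbon swap; if the observed sense is opposite, the (1S,4S,5S) sulfide from (S)-limonene is used and nothing else changes.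

**Step 1**
Reactants: 1 5-bromo-2-hydroxy-4-methoxybenzaldehyde; 2 3,5-dimethoxystyrene (1.3 equiv)
Product: 3 5-[(E)-3,5-dimethoxystyryl]-2-hydroxy-4-methoxybenzaldehyde
Conditions: Pd(OAc)2 (3 mol%), P(o-tol)3 (6 mol%), Et3N (3 equiv), DMF, 100 °C, 16 h
Reagents that add atoms: none
Why: Mizoroki–Heck reaction: oxidative addition of zerovalent palladium into the C–Br bond, syn-carbopalladation at the terminal styrene carbon and syn-β-hydride elimination give the (E)-stilbene, with the free phenol and aldehyde tolerated and no stereocentre formed.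

**Step 2**
Reactants: 3 5-[(E)-3,5-dimethoxystyryl]-2-hydroxy-4-methoxybenzaldehyde
Product: 4 tert-butyl {2-formyl-5-methoxy-4-[(E)-3,5-dimethoxystyryl]phenyl} carbonate
Conditions: Boc2O (1.1 equiv), DMAP (5 mol%), i-Pr2NEt (10 mol%), THF, 0 °C → rt
Reagents that add atoms: di-tert-butyl dicarbonate, CC(C)(C)OC(=O)OC(=O)OC(C)(C)C
Why: DMAP-catalysed O-acylation (Boc protection) of the phenol installs the carbonate that the key step transfers to the benzylic oxygen as a leaving group; no stereocentre is formed.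

**Step 3**
Reactants: 5 3,4-dimethoxybenzyl bromide; 6 (1R,4R,5R)-isothiocineole (1.0 equiv)
Product: 7 (1R,4R,5R)-6-(3,4-dimethoxybenzyl)-4,7,7-trimethyl-6-thiabicyclo[3.2.1]octan-6-ium tetrafluoroborate
Conditions: NaBF4 (3 equiv), CH2Cl2/H2O (1:1), rt, 24 h; crystallise from CH2Cl2/Et2O
Reagents that add atoms: sodium tetrafluoroborate, [Na+].F[B-](F)(F)F
Why: SN2 S-alkylation of the thioether by the reactive benzylic bromide on the exposed exo lone pair, with bromide-to-tetrafluoroborate exchange, gives one sulfonium diastereomer while the three carbon stereocentres of 6 are untouched.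

**Step 4**
Reactants: 4 tert-butyl {2-formyl-5-methoxy-4-[(E)-3,5-dimethoxystyryl]phenyl} carbonate; 8 3,5-dimethoxyphenylmagnesium chloride (commercial 1.0 M THF solution, 1.05 equiv); 7 the sulfonium tetrafluoroborate (1.3 equiv)
Product: 12 (2S,3S)-2-(3,4-dimethoxyphenyl)-3-(3,5-dimethoxyphenyl)-6-methoxy-5-[(E)-3,5-dimethoxystyryl]-2,3-dihydro-1-benzofuran, via chloromagnesium alkoxide 9 (not isolated), via ortho-quinone methide 10 (not isolated), via sulfonium ylide 11 (not isolated)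
Conditions: 8, THF, –78 → –30 °C; recool to –78 °C; add 11 [from 7 + LiN(SiMe3)2 (1.25 equiv), THF, –78 °C] by cannula; –78 → 0 °C, 3 h; aq NH4Cl; sulfide 6 recovered
Reagents that add atoms: none
Why: Proposed new method: 1,2-addition of 8 to the aldehyde gives 9, whose alkoxide takes over the Boc group and expels tert-butyl carbonate to unveil 10; the nucleophilic ylide carbon of 11 adds to the electrophilic methide carbon and the magnesium phenoxide then displaces the sulfide by 5-exo-tet SN2 with inversion (formal [4+1] annulation); the ylide reacts with its aryl group syn to the sulfur lone pair on the face remote from the CMe2 bridge, which fixes C2 as S, and the anti addition mode places the 3-aryl group trans, which fixes C3 as S; the closest known reactions are sulfur-ylide [4+1] annulations of ortho-quinone methides to trans-2,3-dihydrobenzofurans, Grignard-triggered ortho-quinone methide generation from O-Boc salicylaldehydes, and isothiocineole benzylide epoxidations and aziridinations.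

**Step 5**
Reactants: 12 (2S,3S)-2-(3,4-dimethoxyphenyl)-3-(3,5-dimethoxyphenyl)-6-methoxy-5-[(E)-3,5-dimethoxystyryl]-2,3-dihydro-1-benzofuran
Product: 13 5-[(E)-2-[(2S,3S)-2-(3,4-dihydroxyphenyl)-3-(3,5-dihydroxyphenyl)-6-hydroxy-2,3-dihydro-1-benzofuran-5-yl]ethenyl]benzene-1,3-diol (CNP0263230.1)
Conditions: BBr3 (1 M in CH2Cl2, 14 equiv), CH2Cl2, –78 °C → rt, dark; quench MeOH then H2O at –78 °C; reverse-phase purification
Reagents that add atoms: none
Why: Lewis-acid aryl methyl ether cleavage (BBr3 O-demethylation) proceeds by bromide SN2 attack on each boron-activated O–CH3, so the bonds cleaved do not involve the stereocentres, and any reversible C2–O ionisation re-closes to the more stable trans isomer with C3 intact.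

**Compound list**
1 | 5-bromo-2-hydroxy-4-methoxybenzaldehyde | O=Cc1cc(Br)c(OC)cc1O | starting material
2 | 3,5-dimethoxystyrene | C=Cc1cc(OC)cc(OC)c1 | starting material
3 | 5-[(E)-3,5-dimethoxystyryl]-2-hydroxy-4-methoxybenzaldehyde | O=Cc1cc(/C=C/c2cc(OC)cc(OC)c2)c(OC)cc1O | intermediate
4 | tert-butyl {2-formyl-5-methoxy-4-[(E)-3,5-dimethoxystyryl]phenyl} carbonate | O=Cc1cc(/C=C/c2cc(OC)cc(OC)c2)c(OC)cc1OC(=O)OC(C)(C)C | intermediate
5 | 3,4-dimethoxybenzyl bromide | COc1ccc(CBr)cc1OC | starting material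
6 | (1R,4R,5R)-4,7,7-trimethyl-6-thiabicyclo[3.2.1]octane, (1R,4R,5R)-isothiocineole | C[C@@H]1CC[C@@H]2C[C@H]1SC2(C)C | starting material
7 | (1R,4R,5R)-6-(3,4-dimethoxybenzyl)-4,7,7-trimethyl-6-thiabicyclo[3.2.1]octan-6-ium tetrafluoroborate (one diastereomer at sulfur, benzyl on the exo face; sulfur configuration not encoded) | C[C@@H]1CC[C@@H]2C[C@H]1[S+](Cc1ccc(OC)c(OC)c1)C2(C)C.F[B-](F)(F)F | intermediate
8 | 3,5-dimethoxyphenylmagnesium chloride | COc1cc(OC)cc([Mg]Cl)c1 | starting material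
9 | chloromagnesium {2-[(tert-butoxycarbonyl)oxy]-4-methoxy-5-[(E)-3,5-dimethoxystyryl]phenyl}(3,5-dimethoxyphenyl)methanolate, racemic, not isolated | COc1cc(OC)cc(C(O[Mg]Cl)c2cc(/C=C/c3cc(OC)cc(OC)c3)c(OC)cc2OC(=O)OC(C)(C)C)c1 | intermediate
10 | (6E)-6-[(3,5-dimethoxyphenyl)methylidene]-3-methoxy-4-[(E)-3,5-dimethoxystyryl]cyclohexa-2,4-dien-1-one, not isolated | COc1cc(OC)cc(/C=C2/C(=O)C=C(OC)C(/C=C/c3cc(OC)cc(OC)c3)=C2)c1 | intermediate
11 | (1R,4R,5R)-4,7,7-trimethyl-6-thiabicyclo[3.2.1]octan-6-ium-6-yl (3,4-dimethoxyphenyl)methanide, not isolated | C[C@@H]1CC[C@@H]2C[C@H]1[S+]([CH-]c1ccc(OC)c(OC)c1)C2(C)C | intermediate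
12 | (2S,3S)-2-(3,4-dimethoxyphenyl)-3-(3,5-dimethoxyphenyl)-6-methoxy-5-[(E)-3,5-dimethoxystyryl]-2,3-dihydro-1-benzofuran | COc1cc(OC)cc(/C=C/c2cc3c(cc2OC)O[C@H](c2ccc(OC)c(OC)c2)[C@H]3c2cc(OC)cc(OC)c2)c1 | intermediate
13 | 5-[(E)-2-[(2S,3S)-2-(3,4-dihydroxyphenyl)-3-(3,5-dihydroxyphenyl)-6-hydroxy-2,3-dihydro-1-benzofuran-5-yl]ethenyl]benzene-1,3-diol | Oc1cc(O)cc(/C=C/c2cc3c(cc2O)O[C@H](c2ccc(O)c(O)c2)[C@H]3c2cc(O)cc(O)c2)c1 | target

**Step count**
Total: 5 steps. Longest linear sequence: 4 steps (1 → 3 → 4 → 12 → 13); step 3 is a one-step side branch.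

**Steps most likely to fail, with fallbacks**

Step 4 is the most likely to fail. The ylide may be consumed by the carbonate, 10 may oligomerise before capture, or the trans/cis or facial selectivity may be low. The fallback sets out from 3 and comes back at 12; it separates quinone methide release from the C–C bond formation. Aldehyde 3 is treated with 8 (2.2 equiv, THF, 0 °C) to give racemic 2-[(3,5-dimethoxyphenyl)(hydroxy)methyl]-5-methoxy-4-[(E)-3,5-dimethoxystyryl]phenol F1. F1 with p-toluenesulfinic acid (CH2Cl2, rt) gives the bench-stable racemic sulfone 2-[(3,5-dimethoxyphenyl)(4-methylbenzenesulfonyl)methyl]-5-methoxy-4-[(E)-3,5-dimethoxystyryl]phenol F2. F2 and 7 with Cs2CO3 (3 equiv, CH2Cl2/MeCN, –20 °C → rt) release 10 by 1,4-elimination of sulfinate while 11 is formed slowly alongside, and the same annulation gives 12.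

Step 5 is next. Seven methyl ethers must be cleaved in the presence of an acid-sensitive stilbene and a benzylic ether. The fallback sets out from 1 and comes back at 13; it demethylates before the alkene exists and finishes under mild base.
- Bromide 1 is Boc-protected (Boc2O, DMAP cat., THF) to tert-butyl (4-bromo-2-formyl-5-methoxyphenyl) carbonate F3.
- The step 4 protocol with 8 and 7 runs through chloromagnesium {5-bromo-2-[(tert-butoxycarbonyl)oxy]-4-methoxyphenyl}(3,5-dimethoxyphenyl)methanolate F4 and (6E)-4-bromo-6-[(3,5-dimethoxyphenyl)methylidene]-3-methoxycyclohexa-2,4-dien-1-one F5, neither isolated, to (2S,3S)-5-bromo-2-(3,4-dimethoxyphenyl)-3-(3,5-dimethoxyphenyl)-6-methoxy-2,3-dihydro-1-benzofuran F6.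
- BBr3 (CH2Cl2, –78 °C → rt) gives (2S,3S)-5-bromo-2-(3,4-dihydroxyphenyl)-3-(3,5-dihydroxyphenyl)-2,3-dihydro-1-benzofuran-6-ol F7.
- Ac2O/pyridine gives (2S,3S)-6-acetoxy-5-bromo-2-(3,4-diacetoxyphenyl)-3-(3,5-diacetoxyphenyl)-2,3-dihydro-1-benzofuran F8.
- Heck coupling with 3,5-diacetoxystyrene (Pd(OAc)2, P(o-tol)3, Et3N, MeCN, 85 °C) gives (2S,3S)-6-acetoxy-2-(3,4-diacetoxyphenyl)-3-(3,5-diacetoxyphenyl)-5-[(E)-3,5-diacetoxystyryl]-2,3-dihydro-1-benzofuran F9.
- Methanolysis (K2CO3, MeOH, 0 °C, argon, then AcOH) gives 13.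

Step 1 is third. The phenoxide para to bromine slows oxidative addition, and some α-arylation of the styrene is possible. The fallback sets out from 1 and comes back at 3; it replaces alkene C–H arylation by coupling with a preformed vinyl metal. Commercial 1-ethynyl-3,5-dimethoxybenzene is hydroborated with pinacolborane (Cp2Zr(H)Cl 5 mol%, Et3N cat., 60 °C) to (E)-2-[2-(3,5-dimethoxyphenyl)ethenyl]-4,4,5,5-tetramethyl-1,3,2-dioxaborolane F10. Suzuki–Miyaura coupling of F10 with 1 (PdCl2(dppf) 3 mol%, K3PO4, dioxane/H2O, 80 °C) gives 3 with the alkene geometry fixed by the boronate.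

**Further compounds**
F1 | step 4 | 2-[(3,5-dimethoxyphenyl)(hydroxy)methyl]-5-methoxy-4-[(E)-3,5-dimethoxystyryl]phenol, racemic | COc1cc(OC)cc(C(O)c2cc(/C=C/c3cc(OC)cc(OC)c3)c(OC)cc2O)c1
F2 | step 4 | 2-[(3,5-dimethoxyphenyl)(4-methylbenzenesulfonyl)methyl]-5-methoxy-4-[(E)-3,5-dimethoxystyryl]phenol, racemic | COc1cc(OC)cc(C(c2cc(/C=C/c3cc(OC)cc(OC)c3)c(OC)cc2O)S(=O)(=O)c2ccc(C)cc2)c1
F3 | step 5 | tert-butyl (4-bromo-2-formyl-5-methoxyphenyl) carbonate | O=Cc1cc(Br)c(OC)cc1OC(=O)OC(C)(C)C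
F4 | step 5 | chloromagnesium {5-bromo-2-[(tert-butoxycarbonyl)oxy]-4-methoxyphenyl}(3,5-dimethoxyphenyl)methanolate, racemic, not isolated | COc1cc(OC)cc(C(O[Mg]Cl)c2cc(Br)c(OC)cc2OC(=O)OC(C)(C)C)c1
F5 | step 5 | (6E)-4-bromo-6-[(3,5-dimethoxyphenyl)methylidene]-3-methoxycyclohexa-2,4-dien-1-one, not isolated | COc1cc(OC)cc(/C=C2/C(=O)C=C(OC)C(Br)=C2)c1
F6 | step 5 | (2S,3S)-5-bromo-2-(3,4-dimethoxyphenyl)-3-(3,5-dimethoxyphenyl)-6-methoxy-2,3-dihydro-1-benzofuran | Brc1cc2c(cc1OC)O[C@H](c1ccc(OC)c(OC)c1)[C@H]2c1cc(OC)cc(OC)c1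
F7 | step 5 | (2S,3S)-5-bromo-2-(3,4-dihydroxyphenyl)-3-(3,5-dihydroxyphenyl)-2,3-dihydro-1-benzofuran-6-ol | Brc1cc2c(cc1O)O[C@H](c1ccc(O)c(O)c1)[C@H]2c1cc(O)cc(O)c1
F8 | step 5 | (2S,3S)-6-acetoxy-5-bromo-2-(3,4-diacetoxyphenyl)-3-(3,5-diacetoxyphenyl)-2,3-dihydro-1-benzofuran | Brc1cc2c(cc1OC(C)=O)O[C@H](c1ccc(OC(C)=O)c(OC(C)=O)c1)[C@H]2c1cc(OC(C)=O)cc(OC(C)=O)c1
F9 | step 5 | (2S,3S)-6-acetoxy-2-(3,4-diacetoxyphenyl)-3-(3,5-diacetoxyphenyl)-5-[(E)-3,5-diacetoxystyryl]-2,3-dihydro-1-benzofuran | CC(=O)Oc1cc(OC(C)=O)cc(/C=C/c2cc3c(cc2OC(C)=O)O[C@H](c2ccc(OC(C)=O)c(OC(C)=O)c2)[C@H]3c2cc(OC(C)=O)cc(OC(C)=O)c2)c1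
F10 | step 1 | (E)-2-[2-(3,5-dimethoxyphenyl)ethenyl]-4,4,5,5-tetramethyl-1,3,2-dioxaborolane | COc1cc(OC)cc(/C=C/B2OC(C)(C)C(C)(C)O2)c1
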